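**Strategy.** Ring C of the isoflavanone is taken apart at O1–C8a, C4–C4a and O1–C2, so that ring A becomes a 3-methoxy-5-oxygenated benzyne and everything else a 2-(chromen-6-yl)acrylic acid. The feature exploited is that O1 (on C8a) and the carbonyl carbon C4 (on C4a) are ortho on ring A, with the C5 methoxy group flanking C4a, which is the native regiochemistry of carboxylate addition to a 3-methoxyaryne. Fluoride releases the aryne from an ortho-silylaryl triflate; O-arylation, O-to-C acyl shift and 6-endo oxa-Michael closure give the racemic bis-MOM isoflavanone in one flask. C3 is set last, by catalytic enantioselective protonation of an enol silane.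

Key step: step 8

Remarks on the chemistry (assumptions):
- The target is the (3S) ketone (priorities C4 > C2 > aryl > H). The sense of induction of the protonation catalyst on a chromanone enol silane must be checked in a test run; whichever enantiomer of the BINOL-derived acid gives the S ketone is meant.
- The C8 oxygen of the pendant chromene is brought in as a catechol hydroxyl and carried as a MOM ether, because a methyl ether at that site could not be cleaved later beside the C5 methoxy group.
- Both MOM ethers are removed while C3 is still racemic, so that no acid or base treatment follows the step that sets the stereocentre.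
- The parent silylaryl triflate, the bromocatechol aldehyde and the two organometallic reagents (as THF solutions) are taken as catalogue items.

Step 1
Reactants: 1 3-methoxy-2-(trimethylsilyl)phenyl trifluoromethanesulfonate
Product: 3 5-hydroxy-3-methoxy-2-(trimethylsilyl)phenyl trifluoromethanesulfonate, via aryl pinacol boronate 2 (not isolated)
Conditions: B2pin2 (1.0 equiv), [Ir(OMe)(cod)]2 (1.5 mol %), dtbpy (3 mol %), hexane, 60 °C; evaporate; then KHSO5 (as Oxone, 2KHSO5·KHSO4·K2SO4), acetone/H2O, 0 °C to rt; NaHSO3 quench
Reagents that add atoms: potassium peroxymonosulfate, [K+].[O-]S(=O)(=O)OO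
Why: Iridium-catalysed C–H borylation is governed by sterics and should reach only C5, the one C–H of this 1,2,3-trisubstituted arene without an ortho neighbour, while the aryl triflate and the aryl–silicon bond are left alone; peroxymonosulfate then oxidises the C–B bond to C–OH at the same carbon (one-pot C–H borylation/oxidation).

Step 2
Reactants: 3 5-hydroxy-3-methoxy-2-(trimethylsilyl)phenyl trifluoromethanesulfonate
Product: 4 3-methoxy-5-(methoxymethoxy)-2-(trimethylsilyl)phenyl trifluoromethanesulfonate
Conditions: MOMCl (1.5 equiv), i-Pr2NEt (2 equiv), CH2Cl2, 0 °C to rt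
Reagents that add atoms: chloromethyl methyl ether, COCCl
Why: Plain O-alkylation of the phenol (methoxymethyl ether formation) under an amine base, which carries neither fluoride nor alkoxide and so cannot trigger the silyl/triflate pair.

Step 3
Reactants: 5 5-bromo-2,3-dihydroxybenzaldehyde
Product: 6 5-bromo-2-hydroxy-3-(methoxymethoxy)benzaldehyde
Conditions: NaH (2.1 equiv), DMF, 0 °C; then MOMCl (1.0 equiv), 0 °C to rt; aq. NH4Cl
Reagents that add atoms: chloromethyl methyl ether, COCCl
Why: Regioselective Williamson etherification through the dianion: the 3-phenoxide is not conjugated to the formyl group and is the more nucleophilic oxygen, whereas the 2-phenoxide is held as a sodium chelate with the aldehyde, so one equivalent of MOMCl should go to O3.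

Step 4
Reactants: 6 5-bromo-2-hydroxy-3-(methoxymethoxy)benzaldehyde; 7 2-methyl-1-propenylmagnesium bromide
Product: 9 6-bromo-8-(methoxymethoxy)-2,2-dimethyl-2H-chromene, via allylic benzylic carbinol 8 (not isolated)
Conditions: Me2C=CHMgBr (2.5 equiv), THF, 0 °C to rt; aq. NH4Cl; crude, PPTS (2 mol %), toluene, 60 °C
Reagents that add atoms: 2-methyl-1-propenylmagnesium bromide, CC(C)=C[Mg]Br
Why: Grignard 1,2-addition to the salicylaldehyde (the first equivalent only deprotonates the phenol; the carbinol centre of 8 forms racemic and disappears again) is followed by acid-promoted dehydration to an ortho-quinone methide and oxa-6π electrocyclisation, the standard way from salicylaldehydes to 2,2-dimethyl-2H-chromenes, under acid mild enough for the MOM ether in an aprotic solvent.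

Step 5
Reactants: 9 6-bromo-8-(methoxymethoxy)-2,2-dimethyl-2H-chromene; 10 (2-ethoxy-2-oxoethyl)zinc bromide
Product: 11 ethyl 2-[8-(methoxymethoxy)-2,2-dimethyl-2H-chromen-6-yl]acetate
Conditions: BrZnCH2CO2Et (1.5 equiv), Pd(dba)2 (2 mol %), XPhos (4 mol %), THF, 65 °C
Reagents that add atoms: (2-ethoxy-2-oxoethyl)zinc bromide, CCOC(=O)C[Zn]Br
Why: Negishi-type coupling of the aryl bromide with a Reformatsky zinc enolate (palladium-catalysed ester α-arylation) runs under nearly neutral conditions with a zerovalent palladium/biaryl phosphine catalyst that inserts readily into electron-rich aryl bromides, and neither the MOM ether nor the chromene alkene takes part.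

Step 6
Reactants: 11 ethyl 2-[8-(methoxymethoxy)-2,2-dimethyl-2H-chromen-6-yl]acetate
Product: 12 ethyl 2-[8-(methoxymethoxy)-2,2-dimethyl-2H-chromen-6-yl]prop-2-enoate
Conditions: (CH2O)n (3 equiv), K2CO3 (2 equiv), Bu4NI (10 mol %), toluene, 80 °C
Reagents that add atoms: formaldehyde (as paraformaldehyde), C=O
Why: α-Methylenation by aldol addition of the arylacetate enolate to formaldehyde and E1cB loss of water under solid–liquid phase-transfer conditions, a standard entry to 2-arylacrylates.

Step 7
Reactants: 12 ethyl 2-[8-(methoxymethoxy)-2,2-dimethyl-2H-chromen-6-yl]prop-2-enoate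
Product: 13 2-[8-(methoxymethoxy)-2,2-dimethyl-2H-chromen-6-yl]prop-2-enoic acid
Conditions: LiOH·H2O (3 equiv), THF/H2O, rt; then 1 M HCl to pH 3, 0 °C
Reagents that add atoms: lithium hydroxide (supplies the acid OH oxygen), [Li+].[OH-]
Why: Ester saponification at room temperature; acidification only to about pH 3 in the cold should spare the MOM ether and the chromene, and the acrylic acid is used at once to forestall dimerisation.

Step 8
Reactants: 13 2-[8-(methoxymethoxy)-2,2-dimethyl-2H-chromen-6-yl]prop-2-enoic acid; 4 3-methoxy-5-(methoxymethoxy)-2-(trimethylsilyl)phenyl trifluoromethanesulfonate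
Product: 16 racemic 5-methoxy-7-(methoxymethoxy)-3-[8-(methoxymethoxy)-2,2-dimethyl-2H-chromen-6-yl]-2,3-dihydro-4H-chromen-4-one, via aryne 14 (not isolated), via ortho-hydroxyaryl enone 15 (not isolated)
Conditions: 4 (1.5 equiv), CsF (4 equiv), THF (0.03 M), 125 °C, sealed vessel
Reagents that add atoms: none
Why: Fluoride strips the silyl group of 4 and triflate leaves, giving aryne 14; the caesium carboxylate of 13 adds through oxygen to the aryne carbon remote from the methoxy group (future C8a), which puts the aryl anion on the carbon next to OMe (future C4a), where it is inductively stabilised. That anion attacks the neighbouring ester carbonyl through a four-membered alkoxide and the acyl group moves from oxygen to carbon (an anionic Fries-type 1,3-shift), giving the phenoxide of enone 15, which closes ring C by 6-endo-trig oxa-Michael addition to the α-aryl enone. The closest known reaction type is the fluoride-induced insertion of arynes into the C–O bond of α,β-unsaturated carboxylic acids with in situ Michael closure to chroman-4-ones. C3 arises when the enolate is protonated by bifluoride; nothing controls it, so 16 is racemic and C3 is set in step 11. The step needs regioselective aryne capture, which the C5 methoxy group secures, and acyl shift ahead of protonation of the aryl anion, which high temperature, dilution and excess CsF favour.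

Step 9
Reactants: 16 racemic 5-methoxy-7-(methoxymethoxy)-3-[8-(methoxymethoxy)-2,2-dimethyl-2H-chromen-6-yl]-2,3-dihydro-4H-chromen-4-one
Product: 17 racemic 7-hydroxy-3-(8-hydroxy-2,2-dimethyl-2H-chromen-6-yl)-5-methoxy-2,3-dihydro-4H-chromen-4-one
Conditions: HCl (3 M aq.), MeOH/THF, 45 °C
Reagents that add atoms: none
Why: Acid-catalysed acetal cleavage (transacetalisation to dimethoxymethane) removes both MOM ethers at a stage where C3 is still racemic, so acid-induced enolisation costs nothing, and dilute methanolic HCl is routinely tolerated by 2,2-dimethylchromenes.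

Step 10
Reactants: 17 racemic 7-hydroxy-3-(8-hydroxy-2,2-dimethyl-2H-chromen-6-yl)-5-methoxy-2,3-dihydro-4H-chromen-4-one
Product: 18 5-methoxy-4,7-bis(trimethylsilyloxy)-3-[2,2-dimethyl-8-(trimethylsilyloxy)-2H-chromen-6-yl]-2H-chromene
Conditions: TMSOTf (4 equiv), Et3N (6 equiv), CH2Cl2, 0 °C to rt; evaporate, pentane, filter under argon
Reagents that add atoms: trimethylsilyl trifluoromethanesulfonate, C[Si](C)(C)OS(=O)(=O)C(F)(F)F
Why: Soft enolisation with a silyl triflate and a tertiary amine: the only enolisable position is the benzylic C3–H, so a single tetrasubstituted enol silane should form, and the two phenols are capped as TMS ethers in the same operation, which keeps free OH groups away from the next step.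

Step 11
Reactants: 18 5-methoxy-4,7-bis(trimethylsilyloxy)-3-[2,2-dimethyl-8-(trimethylsilyloxy)-2H-chromen-6-yl]-2H-chromene
Product: 20 (3S)-7-hydroxy-3-(8-hydroxy-2,2-dimethyl-2H-chromen-6-yl)-5-methoxy-2,3-dihydro-4H-chromen-4-one, via bis-TMS ether of the S ketone 19 (not isolated)
Conditions: 3,3'-bis(2,4,6-triisopropylphenyl)-BINOL N-triflyl thiophosphoramide (5 mol %, the antipode that furnishes the S ketone), PhOH (1.1 equiv), toluene, rt; then MeOH, 0 °C; pH 7 buffer, neutral silica
Reagents that add atoms: none
Why: Catalytic enantioselective protonation of a silyl enol ether by a chiral Brønsted acid: the confined acid transfers its proton to one face of C3 of the C3=C4 double bond and thereby sets C3 (S), phenol takes up the silyl group and regenerates the acid, and the brief acid-catalysed methanolysis of the two aryl TMS ethers is far too mild to enolise the new ketone.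

**Compound list**

1 | 3-methoxy-2-(trimethylsilyl)phenyl trifluoromethanesulfonate | COc1cccc(OS(=O)(=O)C(F)(F)F)c1[Si](C)(C)C | starting material
2 | 3-methoxy-5-(4,4,5,5-tetramethyl-1,3,2-dioxaborolan-2-yl)-2-(trimethylsilyl)phenyl trifluoromethanesulfonate | COc1cc(B2OC(C)(C)C(C)(C)O2)cc(OS(=O)(=O)C(F)(F)F)c1[Si](C)(C)C | intermediate (not isolated)
3 | 5-hydroxy-3-methoxy-2-(trimethylsilyl)phenyl trifluoromethanesulfonate | COc1cc(O)cc(OS(=O)(=O)C(F)(F)F)c1[Si](C)(C)C | intermediate
4 | 3-methoxy-5-(methoxymethoxy)-2-(trimethylsilyl)phenyl trifluoromethanesulfonate | COc1cc(OCOC)cc(OS(=O)(=O)C(F)(F)F)c1[Si](C)(C)C | intermediate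
5 | 5-bromo-2,3-dihydroxybenzaldehyde | O=Cc1cc(Br)cc(O)c1O | starting material
6 | 5-bromo-2-hydroxy-3-(methoxymethoxy)benzaldehyde | COCOc1cc(Br)cc(C=O)c1O | intermediate
7 | 2-methyl-1-propenylmagnesium bromide | CC(C)=C[Mg]Br | starting material
8 | racemic 4-bromo-2-(1-hydroxy-3-methylbut-2-en-1-yl)-6-(methoxymethoxy)phenol | COCOc1cc(Br)cc(C(O)C=C(C)C)c1O | intermediate (not isolated)
9 | 6-bromo-8-(methoxymethoxy)-2,2-dimethyl-2H-chromene | CC1(C)C=Cc2cc(Br)cc(OCOC)c2O1 | intermediate
10 | (2-ethoxy-2-oxoethyl)zinc bromide | CCOC(=O)C[Zn]Br | starting material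
11 | ethyl 2-[8-(methoxymethoxy)-2,2-dimethyl-2H-chromen-6-yl]acetate | CCOC(=O)Cc1cc(OCOC)c2OC(C)(C)C=Cc2c1 | intermediate
12 | ethyl 2-[8-(methoxymethoxy)-2,2-dimethyl-2H-chromen-6-yl]prop-2-enoate | C=C(C(=O)OCC)c1cc(OCOC)c2OC(C)(C)C=Cc2c1 | intermediate
13 | 2-[8-(methoxymethoxy)-2,2-dimethyl-2H-chromen-6-yl]prop-2-enoic acid | C=C(C(=O)O)c1cc(OCOC)c2OC(C)(C)C=Cc2c1 | intermediate
14 | 3-methoxy-5-(methoxymethoxy)benzyne | COC1=CC(OCOC)=CC#C1 | intermediate (not isolated)
15 | 1-[2-hydroxy-6-methoxy-4-(methoxymethoxy)phenyl]-2-[8-(methoxymethoxy)-2,2-dimethyl-2H-chromen-6-yl]prop-2-en-1-one (formed as its caesium phenoxide) | C=C(C(=O)c1c(O)cc(OCOC)cc1OC)c1cc(OCOC)c2OC(C)(C)C=Cc2c1 | intermediate (not isolated)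
16 | racemic 5-methoxy-7-(methoxymethoxy)-3-[8-(methoxymethoxy)-2,2-dimethyl-2H-chromen-6-yl]-2,3-dihydro-4H-chromen-4-one | COc1cc(OCOC)cc2c1C(=O)C(c1cc(OCOC)c3c(c1)C=CC(C)(C)O3)CO2 | intermediate
17 | racemic 7-hydroxy-3-(8-hydroxy-2,2-dimethyl-2H-chromen-6-yl)-5-methoxy-2,3-dihydro-4H-chromen-4-one | COc1cc(O)cc2c1C(=O)C(c1cc(O)c3c(c1)C=CC(C)(C)O3)CO2 | intermediate
18 | 5-methoxy-4,7-bis(trimethylsilyloxy)-3-[2,2-dimethyl-8-(trimethylsilyloxy)-2H-chromen-6-yl]-2H-chromene | COc1cc(O[Si](C)(C)C)cc2c1C(O[Si](C)(C)C)=C(c1cc(O[Si](C)(C)C)c3c(c1)C=CC(C)(C)O3)CO2 | intermediate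
19 | (3S)-5-methoxy-7-(trimethylsilyloxy)-3-[2,2-dimethyl-8-(trimethylsilyloxy)-2H-chromen-6-yl]-2,3-dihydro-4H-chromen-4-one | COc1cc(O[Si](C)(C)C)cc2c1C(=O)[C@@H](c1cc(O[Si](C)(C)C)c3c(c1)C=CC(C)(C)O3)CO2 | intermediate (not isolated)
20 | (3S)-7-hydroxy-3-(8-hydroxy-2,2-dimethyl-2H-chromen-6-yl)-5-methoxy-2,3-dihydro-4H-chromen-4-one | COc1cc(O)cc2c1C(=O)[C@@H](c1cc(O)c3c(c1)C=CC(C)(C)O3)CO2 | target

**Step count.** Total: 11 steps. Longest linear sequence: 9 steps (steps 3 to 11, from 5); the aryne precursor 4 is a two-step side branch.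

**Steps most likely to fail**

1. Step 8. The aryl anion may be protonated before the acyl group shifts, which stops the cascade at O-arylation. The acrylic acid may also oligomerise at 125 °C, or the aryne may be consumed by ene or [2+2] reaction at the chromene double bond.
Fallback (no aryne; isoflavone cross-coupling and conjugate reduction), setting out from 9 and coming back at 16:
   - Miyaura borylation of 9 (B2pin2, PdCl2(dppf), KOAc, dioxane, 90 °C) should give the chromenyl pinacol boronate F1.
   - Separately, purchased 1-(2,4-dihydroxy-6-methoxyphenyl)ethanone (CC(=O)c1c(O)cc(O)cc1OC) is etherified at the non-chelated para hydroxyl (MOMCl, K2CO3, acetone) to the MOM-protected acetophenone F2.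
   - F2 is condensed with N,N-dimethylformamide dimethyl acetal (95 °C) to the enaminone F3, which is cyclised with I2 and pyridine in CHCl3 to the 3-iodochromone F4.
   - Suzuki–Miyaura coupling of F4 with F1 (PdCl2(dppf), K2CO3, dioxane/H2O, 80 °C) should give the isoflavone F5.
   - Conjugate hydride reduction with LiBH(s-Bu)3 in THF at −78 °C leads back to racemic isoflavanone 16.

2. Step 11 (this fallback also covers step 10). Facial discrimination in the proton transfer may be poor, since the peri C5 methoxy group and the ring oxygen change the shape the catalyst has to read. Adventitious water may also hydrolyse the enol silane before the catalyst acts, which gives racemic ketone.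
Fallback (resolution with recycling instead of asymmetric catalysis), setting out from 17 and coming back at 20: racemic 17 is separated by preparative chromatography on a chiral stationary phase (supercritical CO2/alcohol, neutral) to give 20 directly. The unwanted (R)-enantiomer F6 is racemised through its enol with catalytic Et3N in MeOH at rt and returned to the separation as 17.

3. Step 5. Oxidative addition into the electron-rich aryl bromide may be slow, so that protonation or self-condensation of the zinc enolate wins and the bromide is recovered.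
Fallback (acyl anion chemistry instead of cross-coupling), setting out from 9 and coming back at 12, which bypasses steps 5 and 6: bromine–lithium exchange on 9 (n-BuLi, THF, −78 °C) and inverse addition to diethyl oxalate should give the α-keto ester F7. Wittig methylenation of F7 (Ph3PCH3Br, KN(SiMe3)2, THF, −78 to 0 °C) then gives acrylate 12.

**Further compounds**

F1 | step 8 | 2-[8-(methoxymethoxy)-2,2-dimethyl-2H-chromen-6-yl]-4,4,5,5-tetramethyl-1,3,2-dioxaborolane | CC1(C)C=Cc2cc(B3OC(C)(C)C(C)(C)O3)cc(OCOC)c2O1
F2 | step 8 | 1-[2-hydroxy-6-methoxy-4-(methoxymethoxy)phenyl]ethanone | CC(=O)c1c(O)cc(OCOC)cc1OC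
F3 | step 8 | (E)-3-(dimethylamino)-1-[2-hydroxy-6-methoxy-4-(methoxymethoxy)phenyl]prop-2-en-1-one | CN(C)/C=C/C(=O)c1c(O)cc(OCOC)cc1OC
F4 | step 8 | 3-iodo-5-methoxy-7-(methoxymethoxy)-4H-chromen-4-one | COc1cc(OCOC)cc2occ(I)c(=O)c12
F5 | step 8 | 5-methoxy-7-(methoxymethoxy)-3-[8-(methoxymethoxy)-2,2-dimethyl-2H-chromen-6-yl]-4H-chromen-4-one | COc1cc(OCOC)cc2occ(-c3cc(OCOC)c4OC(C)(C)C=Cc4c3)c(=O)c12
F6 | step 11 | (3R)-7-hydroxy-3-(8-hydroxy-2,2-dimethyl-2H-chromen-6-yl)-5-methoxy-2,3-dihydro-4H-chromen-4-one | COc1cc(O)cc2c1C(=O)[C@H](c1cc(O)c3c(c1)C=CC(C)(C)O3)CO2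
F7 | step 5 | ethyl 2-[8-(methoxymethoxy)-2,2-dimethyl-2H-chromen-6-yl]-2-oxoacetate | CCOC(=O)C(=O)c1cc(OCOC)c2OC(C)(C)C=Cc2c1
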